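A direct plan would take 1-(2,3,4,5-tetramethoxyphenyl)ethanone A1, remove two of its four methyl ethers with a chelating Lewis acid to give catechol ketone A2, C-acylate the polyanion of A2 with the silyl-protected aroyl chloride A3 to give 1,3-diketone A4, and close ring C by acid-catalysed cyclodehydration at O1–C2 with loss of the silyl group. Its weakest steps would be:
(a) the double demethylation that frees the 8-oxygen, because it would have to stop after exactly two of four methyl ethers and would rest on chelation control alone;
(b) the acylation of a trianion that carries two free phenoxides, because O-acylation, double acylation and aggregation would compete with the wanted C–C bond;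
(c) the silylation and acid chloride formation on ring B, because they would add steps without adding skeletal complexity.

The new route disconnects both C–C bonds of the ring-C carbonyl carbon, C4a–C4 and C4–C3, and supplies C4 as carbon monoxide. A palladium-catalysed carbonylative annulation would join iodophenol 5 (ring A with O1 on C8a and iodine on C4a), CO and arylacetylene 7 (C2, C3 and ring B) and close the pyranone in the same operation. It exploits the ortho relation of O1 and C4a on ring A and the alkyne oxidation level of C2–C3. The 8-oxygen is marked as a benzyl ether from the first step, so no methyl ether is cleaved, no polyanion is acylated, and ring B needs neither protection nor activation.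

Key step: step 5

Assumption: aldehydes 1 and 6 are taken as purchasable; the target has no stereocentre, so no stereocontrol is needed.

Step 1
Reactants: 1 2-hydroxy-3,4-dimethoxybenzaldehyde
Product: 2 2-(benzyloxy)-3,4-dimethoxybenzaldehyde
Conditions: BnBr (1.2 equiv), K2CO3 (2 equiv), DMF, 60 °C, 4 h
Reagents that add atoms: benzyl bromide BrCc1ccccc1
Why: Williamson ether synthesis: carbonate deprotonates the only phenol of 1 and the phenoxide displaces bromide, so the benzyl ether fixes from the outset which oxygen will become the free 8-OH; no stereocentre is formed.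

Step 2
Reactants: 2 2-(benzyloxy)-3,4-dimethoxybenzaldehyde
Product: 4 2-(benzyloxy)-3,4-dimethoxyphenol, via aryl formate 3 (not isolated)
Conditions: mCPBA (1.2 equiv), CH2Cl2, 0 °C to rt, 3 h; aq. NaHCO3 wash; then K2CO3 (0.2 equiv), MeOH, rt, 1 h
Reagents that add atoms: 3-chloroperoxybenzoic acid O=C(OO)c1cccc(Cl)c1
Why: Dakin-type Baeyer–Villiger oxidation: the peracid adds to the aldehyde and the electron-rich aryl group (ortho and para alkoxy donors) should migrate in preference to hydride to give formate 3, which catalytic carbonate in methanol transesterifies to phenol 4; benzyl and methyl ethers are inert to both reagents.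

Step 3
Reactants: 4 2-(benzyloxy)-3,4-dimethoxyphenol
Product: 5 2-(benzyloxy)-6-iodo-3,4-dimethoxyphenol
Conditions: I2 (1.05 equiv), NaHCO3 (1.5 equiv), THF/H2O (1:1), 0 °C to rt, 2 h
Reagents that add atoms: iodine II
Why: Electrophilic aromatic iodination of a phenoxide: the position para to the OH carries a methoxy group, so iodine should enter the only free ortho position C6 (also para to the 3-OMe), whereas C5 is meta to the phenoxide oxygen; one equivalent of iodine under bicarbonate buffering limits a second iodination and oxidation of the ring.

Step 4
Reactants: 6 3-hydroxy-4,5-dimethoxybenzaldehyde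
Product: 7 5-ethynyl-2,3-dimethoxyphenol
Conditions: dimethyl (1-diazo-2-oxopropyl)phosphonate (1.3 equiv), K2CO3 (3 equiv), MeOH, 0 °C to rt, 12 h; aq. NH4Cl
Reagents that add atoms: dimethyl (1-diazo-2-oxopropyl)phosphonate COP(=O)(OC)C(=[N+]=[N-])C(C)=O
Why: Seyferth–Gilbert homologation in the Ohira–Bestmann variant: methoxide deacetylates the reagent, the diazomethylphosphonate anion olefinates the aldehyde in the Horner–Wadsworth–Emmons manner, and the diazoalkene loses N2 with a 1,2-hydrogen shift to give the terminal alkyne; the phenoxide is meta to the aldehyde, does not lower its electrophilicity by resonance, and is reprotonated on work-up.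

Step 5
Reactants: 5 2-(benzyloxy)-6-iodo-3,4-dimethoxyphenol; 7 5-ethynyl-2,3-dimethoxyphenol (1.2 equiv)
Product: 10 8-(benzyloxy)-2-(3-hydroxy-4,5-dimethoxyphenyl)-6,7-dimethoxy-4H-chromen-4-one, via ynone 8 (not isolated), via enaminone 9 (not isolated)
Conditions: PdCl2(dppf) (5 mol %; dppf = 1,1'-bis(diphenylphosphino)ferrocene), CO (20 bar), Et2NH (solvent), 120 °C, 4 h; dilute HCl work-up
Reagents that add atoms: carbon monoxide [C-]#[O+]
Why: Zerovalent palladium, formed from the divalent precatalyst under CO and amine, inserts into the C–I bond of 5, CO insertion gives an aroyl–palladium species, and the amine-deprotonated alkyne 7 is transferred to palladium and reductively eliminated as ynone 8, which creates C4a–C4 and C4–C3. Diethylamine then adds to C2 of 8 to give enaminone 9, and the phenoxide ortho to the ketone replaces the amine at the same carbon (addition–elimination, 6-endo with respect to the former alkyne), closing the pyranone at O1–C2 and regenerating the amine. The closest known reaction type is the palladium-catalysed carbonylative annulation of ortho-iodophenols with terminal alkynes (carbonylative Sonogashira coupling followed by cyclisation), a known flavone synthesis. No stereocentre is formed. The step needs three selectivities: the site of acylation is fixed by the iodine at C6 of 5; CO insertion before alkynylation is favoured by the CO pressure, which suppresses direct coupling to a 2-arylbenzofuran; and six-membered closure over 5-exo closure to an aurone is secured by the secondary amine, because amine and phenoxide attack the same carbon C2. Only the hydroxyl ortho to the new ketone can reach C2, so the benzylated 8-oxygen and the remote 3'-OH on ring B should take no part.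

Step 6
Reactants: 10 8-(benzyloxy)-2-(3-hydroxy-4,5-dimethoxyphenyl)-6,7-dimethoxy-4H-chromen-4-one
Product: 11 8-hydroxy-2-(3-hydroxy-4,5-dimethoxyphenyl)-6,7-dimethoxy-4H-chromen-4-one
Conditions: H2 (1 atm), Pd/C (10 wt % Pd on carbon, 10 mol % Pd), EtOAc/MeOH (1:1), rt, 2–4 h
Reagents that add atoms: none
Why: Catalytic hydrogenolysis of the benzylic C–O bond of the aryl benzyl ether should release toluene under one atmosphere of hydrogen at room temperature, conditions under which the pyrone-type C2=C3 bond, the methyl ethers and the phenols are not expected to react; the reaction is stopped once 10 is consumed.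

## Compound list
1 | 2-hydroxy-3,4-dimethoxybenzaldehyde | COc1ccc(C=O)c(O)c1OC | starting material
2 | 2-(benzyloxy)-3,4-dimethoxybenzaldehyde | COc1ccc(C=O)c(OCc2ccccc2)c1OC | intermediate
3 | 2-(benzyloxy)-3,4-dimethoxyphenyl formate (not isolated) | COc1ccc(OC=O)c(OCc2ccccc2)c1OC | intermediate
4 | 2-(benzyloxy)-3,4-dimethoxyphenol | COc1ccc(O)c(OCc2ccccc2)c1OC | intermediate
5 | 2-(benzyloxy)-6-iodo-3,4-dimethoxyphenol | COc1cc(I)c(O)c(OCc2ccccc2)c1OC | intermediate
6 | 3-hydroxy-4,5-dimethoxybenzaldehyde | COc1cc(C=O)cc(O)c1OC | starting material
7 | 5-ethynyl-2,3-dimethoxyphenol | COc1cc(C#C)cc(O)c1OC | intermediate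
8 | 1-[3-(benzyloxy)-2-hydroxy-4,5-dimethoxyphenyl]-3-(3-hydroxy-4,5-dimethoxyphenyl)prop-2-yn-1-one (not isolated) | COc1cc(C#CC(=O)c2cc(OC)c(OC)c(OCc3ccccc3)c2O)cc(O)c1OC | intermediate
9 | 1-[3-(benzyloxy)-2-hydroxy-4,5-dimethoxyphenyl]-3-(diethylamino)-3-(3-hydroxy-4,5-dimethoxyphenyl)prop-2-en-1-one (alkene geometry not defined, not isolated) | CCN(CC)C(=CC(=O)c1cc(OC)c(OC)c(OCc2ccccc2)c1O)c1cc(O)c(OC)c(OC)c1 | intermediate
10 | 8-(benzyloxy)-2-(3-hydroxy-4,5-dimethoxyphenyl)-6,7-dimethoxy-4H-chromen-4-one | COc1cc(-c2cc(=O)c3cc(OC)c(OC)c(OCc4ccccc4)c3o2)cc(O)c1OC | intermediate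
11 | 8-hydroxy-2-(3-hydroxy-4,5-dimethoxyphenyl)-6,7-dimethoxy-4H-chromen-4-one (CNP0264497.0, achiral) | COc1cc(-c2cc(=O)c3cc(OC)c(OC)c(O)c3o2)cc(O)c1OC | target

Total step count: 6. Longest linear sequence: 5 steps (steps 1, 2, 3, 5 and 6).

Steps most likely to fail:

Step 5. The aroyl–palladium species may be captured by diethylamine (salicylamide formation), the alkyne may couple before CO inserts and go on to a 2-arylbenzofuran, or the ynone may close 5-exo to an aurone. The fallback would make the three bonds one after the other. Setting out from 5, palladium-catalysed aminocarbonylation with N,O-dimethylhydroxylamine hydrochloride (Pd(OAc)2, Xantphos, Et3N, CO 1 atm, toluene, 80 °C) would give the Weinreb amide 3-(benzyloxy)-2-hydroxy-N,4,5-trimethoxy-N-methylbenzamide F1. Addition of the bis(bromomagnesium) salt of 7 (from 7 and 2 equiv of EtMgBr in THF, in excess to allow for the phenoxide of F1) would give ynone 8 after acidic work-up. Treatment of 8 with Et2NH in EtOH at rt would close it through 9, and the route would be rejoined at 10.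

Step 3. Iodine may enter C5 as well as C6, a second iodine may follow, or the electron-rich phenol may be oxidised. The fallback would attach carbon C4 by chelation-controlled ortho-formylation in place of halogenation and carbonylation. Setting out from 4, MgCl2, Et3N and paraformaldehyde in MeCN at reflux should formylate only the position ortho to the OH and give 3-(benzyloxy)-2-hydroxy-4,5-dimethoxybenzaldehyde F2. Addition of the bis(bromomagnesium) salt of 7 would give the propargylic alcohol 2-(benzyloxy)-6-[1-hydroxy-3-(3-hydroxy-4,5-dimethoxyphenyl)prop-2-yn-1-yl]-3,4-dimethoxyphenol F3 (racemic; its stereocentre is removed in the next operation). MnO2 in CH2Cl2 would oxidise F3 to ynone 8, and Et2NH in EtOH would close 8, so that the route would be rejoined at 10.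

Step 6. The C2=C3 bond may be reduced to the flavanone once the benzyl group has gone, or the hindered 8-O-benzyl group may be cleaved only slowly. The fallback would replace hydrogenolysis by Lewis-acid debenzylation: setting out from 10, BCl3 (3 equiv) with pentamethylbenzene (3 equiv) as benzyl cation scavenger in CH2Cl2 at −78 °C, followed by a methanol quench, should cleave the benzyl ether without touching the methyl ethers and give 11 directly; no new compound lies on this path.

Further compounds
F1 | step 5 | 3-(benzyloxy)-2-hydroxy-N,4,5-trimethoxy-N-methylbenzamide | CON(C)C(=O)c1cc(OC)c(OC)c(OCc2ccccc2)c1O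
F2 | step 3 | 3-(benzyloxy)-2-hydroxy-4,5-dimethoxybenzaldehyde | COc1cc(C=O)c(O)c(OCc2ccccc2)c1OC
F3 | step 3 | 2-(benzyloxy)-6-[1-hydroxy-3-(3-hydroxy-4,5-dimethoxyphenyl)prop-2-yn-1-yl]-3,4-dimethoxyphenol (racemic) | COc1cc(C#CC(O)c2cc(OC)c(OC)c(OCc3ccccc3)c2O)cc(O)c1OC
F0 | step 6 | none | none
A1 | direct plan | 1-(2,3,4,5-tetramethoxyphenyl)ethanone | CC(=O)c1cc(OC)c(OC)c(OC)c1OC
A2 | direct plan | 1-(2,3-dihydroxy-4,5-dimethoxyphenyl)ethanone | CC(=O)c1cc(OC)c(OC)c(O)c1O
A3 | direct plan | 3-[(tert-butyldimethylsilyl)oxy]-4,5-dimethoxybenzoyl chloride | COc1cc(C(=O)Cl)cc(O[Si](C)(C)C(C)(C)C)c1OC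
A4 | direct plan | 1-(2,3-dihydroxy-4,5-dimethoxyphenyl)-3-{3-[(tert-butyldimethylsilyl)oxy]-4,5-dimethoxyphenyl}propane-1,3-dione | COc1cc(C(=O)CC(=O)c2cc(OC)c(OC)c(O)c2O)cc(O[Si](C)(C)C(C)(C)C)c1OC
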